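**Plan**
1. Retrosynthesis: the two benzyl ethers of ring C and the thioketal masking the side-chain ketone are removed first. Ring A is then opened at C3a–C4 (benzofuran numbering), leaving a 2-arylfuran with a 2-methoxy-1,3-diketone chain on its α-carbon.
2. The chain is cut at C5–C6 into a (5-arylfuran-2-yl)acetic acid and a methoxymethyl ketone carrying a dithiane. The acid is cut at the aryl–furan bond, the ketone at the bond between the dithiane carbon and its CH2.
3. Forward: ring C is joined to the furan by C–H arylation, acid and ketone are joined by a Claisen-type acylation, ring A is closed onto the furan by acid, then ketone and phenols are unmasked.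
4. Enabling feature: C7, C6, C5 and C4 of ring A are the furyl-CH2, C=O, CH(OMe) and C=O of the chain. The furan β-carbon (future C3a) closes a six-membered ring on the C4 carbonyl, and ring A aromatises with C5–OMe and C6–OH already differentiated.
5. Stereochemistry: the target is achiral. The carbinol centre from the epoxide opening and the methoxy-bearing carbon of the diketone are racemic and are erased by oxidation and aromatisation.

Key step: step 8

Remark: ring A positions are numbered as in benzofuran (C3a, C4–C7, C7a) even for the open-chain precursor; the 1,3-diketone is drawn in the diketo form although it should be largely enolised.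

**Step 1**
Reactants: 1 5-bromobenzene-1,3-diol
Product: 2 1,3-bis(benzyloxy)-5-bromobenzene
Conditions: BnBr (2.3 equiv), K2CO3, DMF, 60 °C
Reagents that add atoms: benzyl bromide, BrCc1ccccc1
Why: Williamson etherification of both phenoxides with a reactive benzylic bromide should proceed cleanly, the aryl bromide being inert to K2CO3.

**Step 2**
Reactants: 2 1,3-bis(benzyloxy)-5-bromobenzene; 3 ethyl 2-(furan-2-yl)acetate
Product: 4 ethyl 2-{5-[3,5-bis(benzyloxy)phenyl]furan-2-yl}acetate
Conditions: Pd(OAc)2 (2 mol%), KOAc, DMAc, 130 °C; 3 in twofold excess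
Reagents that add atoms: none
Why: Palladium-catalysed direct C–H arylation by acetate-assisted concerted metalation–deprotonation should occur only at the single free α-position (C5) of the 2-substituted furan, and KOAc is too weak a base to enolise the ester.

**Step 3**
Reactants: 4 ethyl 2-{5-[3,5-bis(benzyloxy)phenyl]furan-2-yl}acetate
Product: 5 2-{5-[3,5-bis(benzyloxy)phenyl]furan-2-yl}acetic acid
Conditions: LiOH·H2O, THF/MeOH/H2O, rt; then cold dilute HCl to pH 3
Reagents that add atoms: lithium hydroxide, [Li+].[OH-]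
Why: Saponification of an unhindered ethyl ester is expected to leave the benzyl ethers and the furan untouched, and the brief cold acidification spares the furan.

**Step 4**
Reactants: 6 2-methylpropanal (isobutyraldehyde)
Product: 7 2-isopropyl-1,3-dithiane
Conditions: HS(CH2)3SH, BF3·OEt2 (cat.), CH2Cl2, 0 °C → rt
Reagents that add atoms: propane-1,3-dithiol, SCCCS
Why: Lewis-acid thioacetalisation of an aliphatic aldehyde is the standard first stage of Corey–Seebach umpolung.

**Step 5**
Reactants: 7 2-isopropyl-1,3-dithiane; 8 2-(methoxymethyl)oxirane (racemic)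
Product: 10 1-(2-isopropyl-1,3-dithian-2-yl)-3-methoxypropan-2-ol (racemic), via 2-lithio-2-isopropyl-1,3-dithiane 9 (not isolated)
Conditions: n-BuLi, THF, −30 → −20 °C; then 8, −20 → 0 °C; H2O
Reagents that add atoms: none
Why: In this Corey–Seebach alkylation the lithiated dithiane should open the monosubstituted epoxide by SN2 attack at its terminal carbon; the carbinol centre comes from the racemic epoxide and is removed in step 6.

**Step 6**
Reactants: 10 1-(2-isopropyl-1,3-dithian-2-yl)-3-methoxypropan-2-ol (racemic)
Product: 11 1-(2-isopropyl-1,3-dithian-2-yl)-3-methoxypropan-2-one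
Conditions: (COCl)2, DMSO, CH2Cl2, −78 °C; Et3N, → 0 °C
Reagents that add atoms: none
Why: Swern oxidation should convert the secondary alcohol to the ketone at −78 °C without oxidising the thioketal sulfur.

**Step 7**
Reactants: 5 2-{5-[3,5-bis(benzyloxy)phenyl]furan-2-yl}acetic acid; 11 1-(2-isopropyl-1,3-dithian-2-yl)-3-methoxypropan-2-one
Product: 14 1-{5-[3,5-bis(benzyloxy)phenyl]furan-2-yl}-5-(2-isopropyl-1,3-dithian-2-yl)-3-methoxypentane-2,4-dione (racemic), via acyl imidazolide 12 (not isolated), via lithium enolate 13 (not isolated)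
Conditions: 5, CDI, THF, rt; separately 11 (3 equiv), LiN(SiMe3)2 (3 equiv), THF, −78 °C; add 12, −78 → −30 °C; AcOH quench
Reagents that add atoms: none
Why: Claisen-type C-acylation of a lithium ketone enolate by an acyl imidazolide should give the 1,3-diketone, because 11 is deprotonated at the methoxymethylene carbon (inductively activated, lithium chelated by OMe) rather than at the neopentyl-like CH2 beside the quaternary dithiane carbon; the excess enolate absorbs the acidic imidazole N–H and the diketone product, and the new C3 stereocentre is racemic, enolisable and lost in step 8.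

**Step 8**
Reactants: 14 1-{5-[3,5-bis(benzyloxy)phenyl]furan-2-yl}-5-(2-isopropyl-1,3-dithian-2-yl)-3-methoxypentane-2,4-dione (racemic)
Product: 15 2-[3,5-bis(benzyloxy)phenyl]-4-[(2-isopropyl-1,3-dithian-2-yl)methyl]-5-methoxybenzofuran-6-ol
Conditions: p-TsOH·H2O (0.3 equiv), toluene, 90 °C, Dean–Stark
Reagents that add atoms: none
Why: Acid protonates the ketone that carries the dithianylmethyl group (future C4), and the furan β-carbon next to the tether (future C3a) adds to it in an intramolecular Friedel–Crafts hydroxyalkylation whose σ-complex is an oxocarbenium ion held by the furan oxygen; rearomatisation of the furan, loss of water from the tertiary furylic carbinol and enolisation of the C6 ketone then make ring A aromatic. The closest known reaction type is the Bradsher-type acid cyclodehydration, in particular the cycloaromatisation of arylacetyl 1,3-dicarbonyl compounds to 2-naphthols and naphthalene-1,3-diols, here run with a 2,5-disubstituted furan as the arene, a variant that is only sparsely documented. Ring A closes in a 6-(enolendo)-exo-trig mode through the new C3a–C4 bond. No stereocentre is formed, and the racemic methoxy-bearing carbon of 14 becomes the sp2 carbon C5. The selectivity needed is that between the two carbonyls and the two furan β-carbons: only the β-carbon beside the tether can reach the chain, and its attack on the nearer ketone would give a four-membered ring, so the 1,3-diketone geometry alone places alkyl at C4, OMe at C5 and OH at C6. The thioketal keeps the side-chain carbonyl from joining in (the unmasked 1,3,5-triketone would cyclise through oxygen to a pyranone), and azeotropic removal of water guards the furan against hydrolytic opening.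

**Step 9**
Reactants: 15 2-[3,5-bis(benzyloxy)phenyl]-4-[(2-isopropyl-1,3-dithian-2-yl)methyl]-5-methoxybenzofuran-6-ol
Product: 16 1-{2-[3,5-bis(benzyloxy)phenyl]-6-hydroxy-5-methoxybenzofuran-4-yl}-3-methylbutan-2-one
Conditions: MeI (excess), CaCO3, MeCN/H2O 9:1, 45 °C
Reagents that add atoms: water, O
Why: Alkylative hydrolysis of the thioketal (S-methylation, ring opening to a thionium ion, capture by water) uses no oxidant or halonium source, so the electron-rich benzofuranol should survive, and insoluble CaCO3 is too weak a base to allow O-methylation of the phenol.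

**Step 10**
Reactants: 16 1-{2-[3,5-bis(benzyloxy)phenyl]-6-hydroxy-5-methoxybenzofuran-4-yl}-3-methylbutan-2-one
Product: 17 moracin Q, 1-[2-(3,5-dihydroxyphenyl)-6-hydroxy-5-methoxybenzofuran-4-yl]-3-methylbutan-2-one
Conditions: H2 (1 atm), Pd/C (10% Pd), EtOAc/MeOH, rt
Reagents that add atoms: none
Why: Catalytic hydrogenolysis of the two aryl benzyl ethers should be selective at 1 atm and room temperature, since the 2-arylbenzofuran and the dialkyl ketone are not reduced under these conditions and the catalyst-poisoning sulfur was removed in step 9.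

**Compound list**
1 | 5-bromobenzene-1,3-diol | Oc1cc(O)cc(Br)c1 | starting material
2 | 1,3-bis(benzyloxy)-5-bromobenzene | Brc1cc(OCc2ccccc2)cc(OCc2ccccc2)c1 | intermediate
3 | ethyl 2-(furan-2-yl)acetate | CCOC(=O)Cc1ccco1 | starting material
4 | ethyl 2-{5-[3,5-bis(benzyloxy)phenyl]furan-2-yl}acetate | CCOC(=O)Cc1ccc(-c2cc(OCc3ccccc3)cc(OCc3ccccc3)c2)o1 | intermediate
5 | 2-{5-[3,5-bis(benzyloxy)phenyl]furan-2-yl}acetic acid | OC(=O)Cc1ccc(-c2cc(OCc3ccccc3)cc(OCc3ccccc3)c2)o1 | intermediate
6 | 2-methylpropanal (isobutyraldehyde) | CC(C)C=O | starting material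
7 | 2-isopropyl-1,3-dithiane | CC(C)C1SCCCS1 | intermediate
8 | 2-(methoxymethyl)oxirane (racemic) | COCC1CO1 | starting material
9 | 2-lithio-2-isopropyl-1,3-dithiane (not isolated) | [Li]C1(C(C)C)SCCCS1 | intermediate
10 | 1-(2-isopropyl-1,3-dithian-2-yl)-3-methoxypropan-2-ol (racemic) | CC(C)C1(CC(O)COC)SCCCS1 | intermediate
11 | 1-(2-isopropyl-1,3-dithian-2-yl)-3-methoxypropan-2-one | CC(C)C1(CC(=O)COC)SCCCS1 | intermediate
12 | 2-{5-[3,5-bis(benzyloxy)phenyl]furan-2-yl}-1-(1H-imidazol-1-yl)ethan-1-one (acyl imidazolide, not isolated) | O=C(Cc1ccc(-c2cc(OCc3ccccc3)cc(OCc3ccccc3)c2)o1)n1ccnc1 | intermediate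
13 | lithium (Z)-1-(2-isopropyl-1,3-dithian-2-yl)-3-methoxyprop-2-en-2-olate (lithium enolate of 11, not isolated; Z expected from chelation, geometry without consequence) | [Li]O/C(CC1(C(C)C)SCCCS1)=C\OC | intermediate
14 | 1-{5-[3,5-bis(benzyloxy)phenyl]furan-2-yl}-5-(2-isopropyl-1,3-dithian-2-yl)-3-methoxypentane-2,4-dione (racemic, C3 enolisable) | CC(C)C1(CC(=O)C(OC)C(=O)Cc2ccc(-c3cc(OCc4ccccc4)cc(OCc4ccccc4)c3)o2)SCCCS1 | intermediate
15 | 2-[3,5-bis(benzyloxy)phenyl]-4-[(2-isopropyl-1,3-dithian-2-yl)methyl]-5-methoxybenzofuran-6-ol | COc1c(O)cc2oc(-c3cc(OCc4ccccc4)cc(OCc4ccccc4)c3)cc2c1CC1(C(C)C)SCCCS1 | intermediate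
16 | 1-{2-[3,5-bis(benzyloxy)phenyl]-6-hydroxy-5-methoxybenzofuran-4-yl}-3-methylbutan-2-one | COc1c(O)cc2oc(-c3cc(OCc4ccccc4)cc(OCc4ccccc4)c3)cc2c1CC(=O)C(C)C | intermediate
17 | moracin Q, 1-[2-(3,5-dihydroxyphenyl)-6-hydroxy-5-methoxybenzofuran-4-yl]-3-methylbutan-2-one (achiral) | COc1c(O)cc2oc(-c3cc(O)cc(O)c3)cc2c1CC(=O)C(C)C | target

Total number of steps: 10. Longest linear sequence: 7 steps (steps 1, 2, 3, 7, 8, 9, 10; the branch through steps 4, 5, 6 is equally long).

**Steps most likely to fail**

Step 8. Attack of the furan β-carbon on the ketone may be slow. Acid-driven side reactions could then take over: hydrolytic opening of the furan by the water released, retro-Claisen cleavage of the diketone, loss of thiol from the β-keto thioketal, or acid-induced migration of benzyl groups on ring C. The fallback builds ring A from a benzene precursor and closes the furan last; it sets out from bromide 2 and comes back at the target 17.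
- Commercial 3-bromo-4,5-dihydroxybenzaldehyde is methylated at its more acidic 4-hydroxyl (MeI, Li2CO3, DMF) to 3-bromo-5-hydroxy-4-methoxybenzaldehyde F1, then benzylated (BnBr, K2CO3) to 3-(benzyloxy)-5-bromo-4-methoxybenzaldehyde F2.
- Baeyer–Villiger oxidation (mCPBA) and methanolysis of the aryl formate (K2CO3, MeOH) give 3-(benzyloxy)-5-bromo-4-methoxyphenol F3.
- NIS should iodinate F3 ortho to the hydroxyl and para to the benzyloxy group, giving 5-(benzyloxy)-3-bromo-2-iodo-4-methoxyphenol F4.
- Sonogashira coupling of 2 with ethynyltrimethylsilane (PdCl2(PPh3)2, CuI, Et3N, 70 °C) gives {[3,5-bis(benzyloxy)phenyl]ethynyl}trimethylsilane F5.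
- Desilylative Sonogashira coupling of F5 at the iodide of F4 (PdCl2(PPh3)2, CuI, Bu4NF, Et3N, DMF, 70 °C), followed in the same flask by 5-endo-dig closure of the ortho-alkynylphenol, gives 6-(benzyloxy)-2-[3,5-bis(benzyloxy)phenyl]-4-bromo-5-methoxybenzofuran F6.
- Palladium-catalysed α-arylation of 3-methylbutan-2-one at its methyl group (Pd2(dba)3, XPhos, NaOt-Bu, toluene, 80 °C) gives 1-{6-(benzyloxy)-2-[3,5-bis(benzyloxy)phenyl]-5-methoxybenzofuran-4-yl}-3-methylbutan-2-one F7.
- Hydrogenolysis of the three benzyl ethers of F7 (H2, Pd/C) gives 17.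

Step 7. The enolate may act as a base towards the acidic furylacetyl imidazolide instead of being acylated, O-acylation may compete, and part of 11 may be deprotonated on the dithiane side. The fallback replaces acylation by aldol addition and oxidation; it sets out from ester 4 and comes back at 14.
- i-Bu2AlH at −78 °C reduces 4 to 2-{5-[3,5-bis(benzyloxy)phenyl]furan-2-yl}acetaldehyde F8.
- Enolate 13 (slight excess, −78 °C) adds to F8 faster than protons are exchanged, giving 5-{5-[3,5-bis(benzyloxy)phenyl]furan-2-yl}-4-hydroxy-1-(2-isopropyl-1,3-dithian-2-yl)-3-methoxypentan-2-one F9 (racemic diastereomer mixture).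
- Swern oxidation of the carbinol of F9 gives 14.
- This cures proton transfer and O-acylation but not deprotonation on the dithiane side.

Step 9. S-Methylation of the thioketal next to a quaternary carbon may be sluggish, and forcing it invites O-methylation of the C6 phenol or degradation of the electron-rich benzofuran. The fallback dispenses with the thioketal and builds the isopropyl ketone after ring A; it sets out from acid 5 through its imidazolide 12 and comes back at 16.
- The dianion of methyl 4-methoxy-3-oxobutanoate (NaH, then n-BuLi, THF, −78 °C) is acylated at C4 by 12, giving methyl 6-{5-[3,5-bis(benzyloxy)phenyl]furan-2-yl}-4-methoxy-3,5-dioxohexanoate F10.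
- Acid closure as in step 8 (p-TsOH·H2O, toluene, Dean–Stark) gives methyl 2-{2-[3,5-bis(benzyloxy)phenyl]-6-hydroxy-5-methoxybenzofuran-4-yl}acetate F11. Lactonisation of the dioxo ester to a pyranone is the competing path, which is why this variant is not the first choice.
- Me(MeO)NH·HCl and i-PrMgCl (THF, −20 °C) convert F11 into 2-{2-[3,5-bis(benzyloxy)phenyl]-6-hydroxy-5-methoxybenzofuran-4-yl}-N-methoxy-N-methylacetamide F12.
- Further i-PrMgCl (0 °C) gives ketone 16.

**Further compounds**
F1 | step 8 | 3-bromo-5-hydroxy-4-methoxybenzaldehyde | O=Cc1cc(O)c(OC)c(Br)c1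
F2 | step 8 | 3-(benzyloxy)-5-bromo-4-methoxybenzaldehyde | O=Cc1cc(OCc2ccccc2)c(OC)c(Br)c1
F3 | step 8 | 3-(benzyloxy)-5-bromo-4-methoxyphenol | Oc1cc(OCc2ccccc2)c(OC)c(Br)c1
F4 | step 8 | 5-(benzyloxy)-3-bromo-2-iodo-4-methoxyphenol | Oc1cc(OCc2ccccc2)c(OC)c(Br)c1I
F5 | step 8 | {[3,5-bis(benzyloxy)phenyl]ethynyl}trimethylsilane | C[Si](C)(C)C#Cc1cc(OCc2ccccc2)cc(OCc2ccccc2)c1
F6 | step 8 | 6-(benzyloxy)-2-[3,5-bis(benzyloxy)phenyl]-4-bromo-5-methoxybenzofuran | COc1c(OCc2ccccc2)cc2oc(-c3cc(OCc4ccccc4)cc(OCc4ccccc4)c3)cc2c1Br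
F7 | step 8 | 1-{6-(benzyloxy)-2-[3,5-bis(benzyloxy)phenyl]-5-methoxybenzofuran-4-yl}-3-methylbutan-2-one | COc1c(OCc2ccccc2)cc2oc(-c3cc(OCc4ccccc4)cc(OCc4ccccc4)c3)cc2c1CC(=O)C(C)C
F8 | step 7 | 2-{5-[3,5-bis(benzyloxy)phenyl]furan-2-yl}acetaldehyde | O=CCc1ccc(-c2cc(OCc3ccccc3)cc(OCc3ccccc3)c2)o1
F9 | step 7 | 5-{5-[3,5-bis(benzyloxy)phenyl]furan-2-yl}-4-hydroxy-1-(2-isopropyl-1,3-dithian-2-yl)-3-methoxypentan-2-one (racemic diastereomer mixture) | CC(C)C1(CC(=O)C(OC)C(O)Cc2ccc(-c3cc(OCc4ccccc4)cc(OCc4ccccc4)c3)o2)SCCCS1
F10 | step 9 | methyl 6-{5-[3,5-bis(benzyloxy)phenyl]furan-2-yl}-4-methoxy-3,5-dioxohexanoate (racemic) | COC(=O)CC(=O)C(OC)C(=O)Cc1ccc(-c2cc(OCc3ccccc3)cc(OCc3ccccc3)c2)o1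
F11 | step 9 | methyl 2-{2-[3,5-bis(benzyloxy)phenyl]-6-hydroxy-5-methoxybenzofuran-4-yl}acetate | COC(=O)Cc1c(OC)c(O)cc2oc(-c3cc(OCc4ccccc4)cc(OCc4ccccc4)c3)cc12
F12 | step 9 | 2-{2-[3,5-bis(benzyloxy)phenyl]-6-hydroxy-5-methoxybenzofuran-4-yl}-N-methoxy-N-methylacetamide | CON(C)C(=O)Cc1c(OC)c(O)cc2oc(-c3cc(OCc4ccccc4)cc(OCc4ccccc4)c3)cc12
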